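**Retrosynthetic overview**

1. Numbering (benzo[7]annulene core): C5 and C6 oxygenated, C7–H, C8 bears flavan 1, C9–H, C9a/C4a ring fusion, C1 bears flavan 2, C3/C4 hydroxylated. The strategy rests on the C5(=O)–C6(O)=C7 unit of the seven-membered tropolone ring: the C6=C7 enol-ether double bond next to the C5 carbonyl is the condensation product of an aryl benzyloxymethyl ketone (C5–C6) with an aldehyde carbon (C7).
2. Last ring formed: C6=C7 by intramolecular aldol condensation of keto-enal 26, whose (Z)-C8=C9 bond holds the aryl ring cis to the formyl group. Global hydrogenolysis follows.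
3. Both pyran rings (O1–C2 of flavan 1 and of flavan 2) close together by a double Mitsunobu reaction with inversion, after double chelation-controlled reduction of a bis(α-benzyloxy ketone). The two C2–C(sp2) bonds come from one aryl/vinyl dilithio species and two molecules of Weinreb amide 8.
4. Amide 8 comes from 3,5-bis(benzyloxy)phenol and methyl (R)-glycidate, which supplies both C3 centres. Dibromide 20 comes from 4-(benzyloxy)-3-hydroxybenzaldehyde by ortho-iodination, para-bromination, an (E)-selective bromo-olefination that sets C8=C9, and an aryl Grignard addition to benzyloxyacetaldehyde for C5–C6.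
5. Ring order: benzo ring and the two phloroglucinol rings are bought; the two pyran rings form in step 15; the seven-membered ring forms in step 18.

Key step: step 18

Remark: the carbinol carbon made in step 11 (the later C5) forms as both epimers and is carried as a mixture in 19, 20 and 22–25 until step 17 makes it the ketone; its SMILES carry no descriptor.
Remark: arene and side-chain carbons of all intermediates are referred to by the final benzo[7]annulene numbers; 1, 3, 9, 13 and 17 are taken as commercial.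

**Fragment 1: Weinreb amide 8**

Step 1
Reactants: 1 3,5-bis(benzyloxy)phenol
Product: 2 3,5-bis(benzyloxy)-2-iodophenol
Conditions: NIS (1.0 equiv), CH2Cl2, −20 °C
Reagents that add atoms: N-iodosuccinimide, O=C1CCC(=O)N1I
Why: Electrophilic aromatic iodination directed by the free hydroxyl should take the ortho position, which is less hindered than the position between the two benzyloxy groups, and one equivalent at low temperature limits di-iodination.

Step 2
Reactants: 2 3,5-bis(benzyloxy)-2-iodophenol, 3 methyl (R)-glycidate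
Product: 6 (R)-5,7-bis(benzyloxy)-3-hydroxychroman-2-one, via aryl Grignard reagent 4 (not isolated), via hydroxy ester 5 (not isolated)
Conditions: MeMgCl (1.0 equiv), LiCl, THF, −30 °C; iPrMgCl·LiCl (1.1 equiv), −30 to 23 °C; CuI (10 mol %), 3, −40 to 0 °C; then p-TsOH (cat.), PhMe, 60 °C
Reagents that add atoms: none
Why: Iodine–magnesium exchange on the magnesium phenoxide gives the aryl Grignard reagent, CuI-catalysed SN2 opening of the epoxide at its CH2 terminus leaves the (R) centre untouched, and acid-catalysed lactonisation closes the aryl lactone, so that the glycidate centre becomes C3 of both later flavan units.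

Step 3
Reactants: 6 (R)-5,7-bis(benzyloxy)-3-hydroxychroman-2-one
Product: 7 (R)-3,5,7-tris(benzyloxy)chroman-2-one
Conditions: BnBr, Ag2O, 4 Å MS, CH2Cl2, 23 °C, dark
Reagents that add atoms: benzyl bromide, BrCc1ccccc1
Why: Silver-oxide-mediated O-benzylation (Purdie-type alkylation) should etherify the α-hydroxyl without a base strong enough to open the aryl lactone or epimerise the α-centre.

Step 4
Reactants: 7 (R)-3,5,7-tris(benzyloxy)chroman-2-one
Product: 8 (R)-2-(benzyloxy)-3-[2,4-bis(benzyloxy)-6-hydroxyphenyl]-N-methoxy-N-methylpropanamide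
Conditions: MeNHOMe·HCl, AlMe3, CH2Cl2, 0 to 23 °C; aq. HCl work-up
Reagents that add atoms: N,O-dimethylhydroxylamine hydrochloride, CNOC.Cl
Why: Weinreb aminolysis of the activated aryl lactone by the aluminium amide opens the ring at the acyl carbon and frees the phenol that later becomes O1 of a pyran ring.

**Fragment 2: dibromide 20**

Step 5
Reactants: 9 4-(benzyloxy)-3-hydroxybenzaldehyde
Product: 10 4-(benzyloxy)-3-hydroxy-2-iodobenzaldehyde
Conditions: ICl, pyridine, 1,4-dioxane, 0 to 23 °C
Reagents that add atoms: iodine monochloride, ClI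
Why: Electrophilic iodination of the phenol should go ortho to the hydroxyl at the position between OH and CHO, the regiochemistry known for 2-halogenation of 3-hydroxy-4-alkoxybenzaldehydes, and this places the handle for the C5–C6 unit at the later C4a.

Step 6
Reactants: 10 4-(benzyloxy)-3-hydroxy-2-iodobenzaldehyde
Product: 11 4-(benzyloxy)-6-bromo-3-hydroxy-2-iodobenzaldehyde
Conditions: NBS, MeCN, 0 °C
Reagents that add atoms: N-bromosuccinimide, O=C1CCC(=O)N1Br
Why: Electrophilic bromination should take the only open position activated by the free hydroxyl, para to it (both ortho positions are blocked), which is the later C1 that will carry flavan 2.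

Step 7
Reactants: 11 4-(benzyloxy)-6-bromo-3-hydroxy-2-iodobenzaldehyde
Product: 12 3,4-bis(benzyloxy)-6-bromo-2-iodobenzaldehyde
Conditions: BnBr, K2CO3, DMF, 23 °C
Reagents that add atoms: benzyl bromide, BrCc1ccccc1
Why: Williamson ether synthesis on the phenoxide caps the last free phenol as its benzyl ether.

Step 8
Reactants: 13 methyl bis(2,2,2-trifluoroethyl)phosphonoacetate
Product: 14 methyl 2-[bis(2,2,2-trifluoroethoxy)phosphoryl]-2-bromoacetate
Conditions: NaH (1.0 equiv), THF, 0 °C; enolate added to Br2 (1.0 equiv), THF, −78 to 0 °C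
Reagents that add atoms: bromine, BrBr
Why: Electrophilic bromination of the sodium enolate of the phosphonoacetate gives the α-bromo phosphonate, with inverse addition at low temperature to limit dibromination.

Step 9
Reactants: 12 3,4-bis(benzyloxy)-6-bromo-2-iodobenzaldehyde, 14 methyl 2-[bis(2,2,2-trifluoroethoxy)phosphoryl]-2-bromoacetate
Product: 15 methyl (E)-3-[3,4-bis(benzyloxy)-6-bromo-2-iodophenyl]-2-bromoprop-2-enoate (aryl cis to the ester)
Conditions: t-BuOK, 18-crown-6, THF, −78 °C
Reagents that add atoms: none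
Why: Horner–Wadsworth–Emmons olefination with the bis(trifluoroethyl) α-bromophosphonate under dissociating conditions (Still–Gennari-type kinetic control) should place the ester cis to the aryl group, giving the (E)-α-bromoacrylate and fixing the C8=C9 geometry needed for the ring closure.

Step 10
Reactants: 15 methyl (E)-3-[3,4-bis(benzyloxy)-6-bromo-2-iodophenyl]-2-bromoprop-2-enoate
Product: 16 (E)-3-[3,4-bis(benzyloxy)-6-bromo-2-iodophenyl]-2-bromoprop-2-en-1-ol
Conditions: i-Bu2AlH (2.5 equiv), CH2Cl2, −78 °C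
Reagents that add atoms: none
Why: Ester reduction with the aluminium hydride at low temperature gives the allylic alcohol without touching the vinyl or aryl halides or the double-bond geometry.

Step 11
Reactants: 16 (E)-3-[3,4-bis(benzyloxy)-6-bromo-2-iodophenyl]-2-bromoprop-2-en-1-ol, 17 2-(benzyloxy)acetaldehyde
Product: 19 (E)-3-{3,4-bis(benzyloxy)-2-[2-(benzyloxy)-1-hydroxyethyl]-6-bromophenyl}-2-bromoprop-2-en-1-ol (both carbinol epimers), via aryl Grignard reagent 18 (not isolated)
Conditions: iPrMgCl·LiCl (2.1 equiv), THF, −40 to −20 °C; 17, −40 to 0 °C; aq. NH4Cl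
Reagents that add atoms: none
Why: After deprotonation of the hydroxyl, iodine–magnesium exchange is selective for the aryl iodide over the aryl and vinyl bromides, and Grignard addition to the aldehyde builds the C5–C6 unit at the alcohol oxidation level.

Step 12
Reactants: 19 diol
Product: 20 bis(tert-butyldimethylsilyl) ether of 19
Conditions: TBSOTf (2.5 equiv), 2,6-lutidine, CH2Cl2, −78 to 0 °C
Reagents that add atoms: tert-butyldimethylsilyl trifluoromethanesulfonate, CC(C)(C)[Si](C)(C)OS(=O)(=O)C(F)(F)F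
Why: Silylation of both hydroxyls (the triflate is chosen for the hindered benzylic carbinol) masks them for the organolithium step.

**Union and endgame**

Step 13
Reactants: 20 bis-silyl ether dibromide, 8 Weinreb amide (2.3 equiv)
Product: 22 bis-ketone (C1 of the arene and C8 each acylated by the (R)-2-(benzyloxy)-3-arylpropanoyl unit), via dilithio species 21 (not isolated)
Conditions: 20, t-BuLi (4.2 equiv), THF, −78 °C; then 8 as its lithium phenoxide (LiN(SiMe3)2, 1.0 equiv per phenol, THF, −78 °C); −78 to −20 °C; aq. NH4Cl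
Reagents that add atoms: none
Why: Double bromine–lithium exchange (with retention at the vinyl carbon) followed by acylation of both carbanions by the Weinreb amide, whose chelated tetrahedral intermediates prevent over-addition, forms both C2–C(sp2) bonds of the flavan units in one flask.

Step 14
Reactants: 22 bis-ketone
Product: 23 bis-carbinol (both new carbinols (S), anti to the neighbouring (R)-benzyloxy centres)
Conditions: Zn(BH4)2, Et2O/THF, −20 to 0 °C
Reagents that add atoms: none
Why: Chelation-controlled (Cram chelate) reduction of the two α-benzyloxy ketones delivers hydride to the face of the five-membered zinc chelate opposite the CH2Ar group, which should give the anti (1S,2R) alcohols, and the enone is reduced in the 1,2 sense.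

Step 15
Reactants: 23 bis-carbinol
Product: 24 bis-chroman (two (2R,3R)-3,5,7-tris(benzyloxy)chroman-2-yl units, on C1 and on C8)
Conditions: PPh3, DIAD, THF, 0 to 23 °C
Reagents that add atoms: none
Why: Double intramolecular Mitsunobu etherification, in which each phenol displaces its activated benzylic or allylic carbinol (6-exo-tet, SN2 with inversion), turns the (S) carbinols into the (2R) centres of the 2,3-cis chromans, a ring closure established for chromans and flavans.

Step 16
Reactants: 24 bis-chroman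
Product: 25 diol (C7 primary allylic alcohol, C5 secondary benzylic alcohol)
Conditions: Bu4NF, THF, 0 to 23 °C; aq. NH4Cl
Reagents that add atoms: none
Why: Fluoride-mediated cleavage of both silyl ethers frees the two hydroxyls, with no base-sensitive group present.

Step 17
Reactants: 25 diol
Product: 26 keto-enal, (Z)-2-[(2R,3R)-3,5,7-tris(benzyloxy)chroman-2-yl]-3-{3,4-bis(benzyloxy)-2-(benzyloxyacetyl)-6-[(2R,3R)-3,5,7-tris(benzyloxy)chroman-2-yl]phenyl}prop-2-enal
Conditions: Dess–Martin periodinane (3 equiv), CH2Cl2, 0 to 23 °C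
Reagents that add atoms: none
Why: Dess–Martin oxidation converts the primary allylic alcohol into the aldehyde and the secondary benzylic alcohol into the ketone without touching benzyl ethers, electron-rich rings or the C8=C9 geometry, and removes the stereocentre at C5.

Step 18
Reactants: 26 keto-enal
Product: 28 nonabenzyl theaflavin (6-O-benzyl, 5-oxo form), via Mannich base 27 (not isolated)
Conditions: pyrrolidine (0.5 equiv), AcOH (0.5 equiv), 4 Å MS, CH2Cl2, 23 to 40 °C
Reagents that add atoms: none
Why: Pyrrolidinium acetate converts the C7 aldehyde into a conjugated iminium ion, the enol of the benzyloxymethyl ketone attacks it through C6 (intramolecular Mannich-type aldol, 7-exo-trig) and closes the seven-membered ring C4a–C5–C6–C7–C8–C9–C9a, and E1cB loss of pyrrolidine then forms the C6=C7 double bond. The closest known reaction type is the amine-salt-catalysed intramolecular aldol (Knoevenagel-type) condensation of aryl ketones with a pendant aldehyde to benzo-fused cycloheptadienones and benzotropones. The elimination gives the fully conjugated 6-benzyloxybenzotropone, which pulls the sequence forward and makes it irreversible. No stereocentre is formed, and the four flavan centres are not alpha to a carbonyl group. The step needs one enolisable site and one acceptor, which the substrate has (C6 is the only acidic CH2 and the enal has no alpha hydrogen because C8 is fully substituted), and it needs the aryl group cis to the formyl group, which step 9 fixes and the later steps carry through with retention, so that no C8=C9 isomerisation through amine addition at C9 (which could open the pyran ring of flavan 1 by loss of phenoxide) has to be relied on.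

Step 19
Reactants: 28 nonabenzyl theaflavin
Product: 29 theaflavin
Conditions: H2 (1 atm), Pd(OH)2/C, THF/MeOH, 23 °C
Reagents that add atoms: none
Why: Hydrogenolysis of the nine benzyl ethers frees the six phenols, the two secondary alcohols and the tropolone hydroxyl, which tautomerises to the 5-hydroxy-6-oxo form drawn for the target.

**Compound list**

1 | 3,5-bis(benzyloxy)phenol | Oc1cc(OCc5ccccc5)cc(OCc5ccccc5)c1 | starting material
2 | 3,5-bis(benzyloxy)-2-iodophenol | Oc1cc(OCc5ccccc5)cc(OCc5ccccc5)c1I | intermediate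
3 | methyl (R)-glycidate | COC(=O)[C@H]1CO1 | starting material
4 | aryl Grignard reagent, chloromagnesium 3,5-bis(benzyloxy)-2-(chloromagnesio)phenoxide (not isolated) | Cl[Mg]Oc1cc(OCc5ccccc5)cc(OCc5ccccc5)c1[Mg]Cl | intermediate
5 | methyl (R)-3-[2,4-bis(benzyloxy)-6-hydroxyphenyl]-2-hydroxypropanoate (present as its magnesium salt, not isolated) | COC(=O)[C@H](O)Cc1c(O)cc(OCc5ccccc5)cc1OCc5ccccc5 | intermediate
6 | (R)-5,7-bis(benzyloxy)-3-hydroxychroman-2-one | O=C1Oc2cc(OCc5ccccc5)cc(OCc5ccccc5)c2C[C@H]1O | intermediate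
7 | (R)-3,5,7-tris(benzyloxy)chroman-2-one | O=C1Oc2cc(OCc5ccccc5)cc(OCc5ccccc5)c2C[C@H]1OCc5ccccc5 | intermediate
8 | (R)-2-(benzyloxy)-3-[2,4-bis(benzyloxy)-6-hydroxyphenyl]-N-methoxy-N-methylpropanamide | CON(C)C(=O)[C@H](OCc5ccccc5)Cc1c(O)cc(OCc5ccccc5)cc1OCc5ccccc5 | intermediate
9 | 4-(benzyloxy)-3-hydroxybenzaldehyde | O=Cc1ccc(OCc5ccccc5)c(O)c1 | starting material
10 | 4-(benzyloxy)-3-hydroxy-2-iodobenzaldehyde | O=Cc1ccc(OCc5ccccc5)c(O)c1I | intermediate
11 | 4-(benzyloxy)-6-bromo-3-hydroxy-2-iodobenzaldehyde | O=Cc1c(Br)cc(OCc5ccccc5)c(O)c1I | intermediate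
12 | 3,4-bis(benzyloxy)-6-bromo-2-iodobenzaldehyde | O=Cc1c(Br)cc(OCc5ccccc5)c(OCc5ccccc5)c1I | intermediate
13 | methyl bis(2,2,2-trifluoroethyl)phosphonoacetate | COC(=O)CP(=O)(OCC(F)(F)F)OCC(F)(F)F | starting material
14 | methyl 2-[bis(2,2,2-trifluoroethoxy)phosphoryl]-2-bromoacetate | COC(=O)C(Br)P(=O)(OCC(F)(F)F)OCC(F)(F)F | intermediate
15 | methyl (E)-3-[3,4-bis(benzyloxy)-6-bromo-2-iodophenyl]-2-bromoprop-2-enoate (aryl cis to ester) | COC(=O)/C(Br)=C\c1c(Br)cc(OCc5ccccc5)c(OCc5ccccc5)c1I | intermediate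
16 | (E)-3-[3,4-bis(benzyloxy)-6-bromo-2-iodophenyl]-2-bromoprop-2-en-1-ol | OC/C(Br)=C\c1c(Br)cc(OCc5ccccc5)c(OCc5ccccc5)c1I | intermediate
17 | 2-(benzyloxy)acetaldehyde | O=CCOCc1ccccc1 | starting material
18 | aryl Grignard reagent from 16, chloromagnesium alkoxide with C4a–MgCl (not isolated) | Cl[Mg]OC/C(Br)=C\c1c(Br)cc(OCc5ccccc5)c(OCc5ccccc5)c1[Mg]Cl | intermediate
19 | (E)-3-{3,4-bis(benzyloxy)-2-[2-(benzyloxy)-1-hydroxyethyl]-6-bromophenyl}-2-bromoprop-2-en-1-ol (both carbinol epimers) | OC/C(Br)=C\c1c(Br)cc(OCc5ccccc5)c(OCc5ccccc5)c1C(O)COCc5ccccc5 | intermediate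
20 | bis(tert-butyldimethylsilyl) ether of 19 | CC(C)(C)[Si](C)(C)OC/C(Br)=C\c1c(Br)cc(OCc5ccccc5)c(OCc5ccccc5)c1C(O[Si](C)(C)C(C)(C)C)COCc5ccccc5 | intermediate
21 | dilithio species from 20, lithium at C1 and at C8 (not isolated) | CC(C)(C)[Si](C)(C)OC/C([Li])=C\c1c([Li])cc(OCc5ccccc5)c(OCc5ccccc5)c1C(O[Si](C)(C)C(C)(C)C)COCc5ccccc5 | intermediate
22 | bis-ketone: (E)-alkene with CH2OTBS cis to the arene; C1 and C8 each carry an (R)-2-(benzyloxy)-3-[2,4-bis(benzyloxy)-6-hydroxyphenyl]propanoyl group; C4a carries CH(OTBS)CH2OBn | CC(C)(C)[Si](C)(C)OC/C(C(=O)[C@H](OCc5ccccc5)Cc2c(O)cc(OCc5ccccc5)cc2OCc5ccccc5)=C\c1c(C(=O)[C@H](OCc5ccccc5)Cc2c(O)cc(OCc5ccccc5)cc2OCc5ccccc5)cc(OCc5ccccc5)c(OCc5ccccc5)c1C(O[Si](C)(C)C(C)(C)C)COCc5ccccc5 | intermediate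
23 | bis-carbinol: 22 with both ketones reduced to (S)-carbinols, each anti to the neighbouring (R)-benzyloxy centre | CC(C)(C)[Si](C)(C)OC/C([C@H](O)[C@H](OCc5ccccc5)Cc2c(O)cc(OCc5ccccc5)cc2OCc5ccccc5)=C\c1c([C@H](O)[C@H](OCc5ccccc5)Cc2c(O)cc(OCc5ccccc5)cc2OCc5ccccc5)cc(OCc5ccccc5)c(OCc5ccccc5)c1C(O[Si](C)(C)C(C)(C)C)COCc5ccccc5 | intermediate
24 | bis-chroman: (2R,3R)-3,5,7-tris(benzyloxy)chroman-2-yl groups on C1 (flavan 2) and C8 (flavan 1); (E)-alkene with CH2OTBS cis to the arene; CH(OTBS)CH2OBn on C4a | CC(C)(C)[Si](C)(C)OC/C([C@H]3Oc4cc(OCc5ccccc5)cc(OCc5ccccc5)c4C[C@H]3OCc5ccccc5)=C\c1c([C@H]3Oc4cc(OCc5ccccc5)cc(OCc5ccccc5)c4C[C@H]3OCc5ccccc5)cc(OCc5ccccc5)c(OCc5ccccc5)c1C(O[Si](C)(C)C(C)(C)C)COCc5ccccc5 | intermediate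
25 | diol: 24 with both silyl ethers removed | OC/C([C@H]3Oc4cc(OCc5ccccc5)cc(OCc5ccccc5)c4C[C@H]3OCc5ccccc5)=C\c1c([C@H]3Oc4cc(OCc5ccccc5)cc(OCc5ccccc5)c4C[C@H]3OCc5ccccc5)cc(OCc5ccccc5)c(OCc5ccccc5)c1C(O)COCc5ccccc5 | intermediate
26 | keto-enal: aryl benzyloxymethyl ketone with flavan 2 on C1 and an ortho (Z)-enal arm carrying flavan 1 (aryl cis to formyl) | O=C/C([C@H]3Oc4cc(OCc5ccccc5)cc(OCc5ccccc5)c4C[C@H]3OCc5ccccc5)=C\c1c([C@H]3Oc4cc(OCc5ccccc5)cc(OCc5ccccc5)c4C[C@H]3OCc5ccccc5)cc(OCc5ccccc5)c(OCc5ccccc5)c1C(=O)COCc5ccccc5 | intermediate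
27 | Mannich base: cyclised 6-(benzyloxy)-7-(pyrrolidin-1-yl)-6,7-dihydrobenzo[7]annulen-5-one (epimers at C6 and C7, not isolated) | O=C1C(OCc5ccccc5)C(N6CCCC6)C([C@H]3Oc4cc(OCc5ccccc5)cc(OCc5ccccc5)c4C[C@H]3OCc5ccccc5)=Cc2c([C@H]3Oc4cc(OCc5ccccc5)cc(OCc5ccccc5)c4C[C@H]3OCc5ccccc5)cc(OCc5ccccc5)c(OCc5ccccc5)c21 | intermediate
28 | nonabenzyl theaflavin (6-O-benzyl, 5-oxo form) | O=C1C(OCc5ccccc5)=CC([C@H]3Oc4cc(OCc5ccccc5)cc(OCc5ccccc5)c4C[C@H]3OCc5ccccc5)=Cc2c([C@H]3Oc4cc(OCc5ccccc5)cc(OCc5ccccc5)c4C[C@H]3OCc5ccccc5)cc(OCc5ccccc5)c(OCc5ccccc5)c21 | intermediate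
29 | theaflavin | O=c1cc([C@H]2Oc3cc(O)cc(O)c3C[C@H]2O)cc2c([C@H]3Oc4cc(O)cc(O)c4C[C@H]3O)cc(O)c(O)c2c1O | target

**Step count**

Total: 19 steps. Longest linear sequence: 14 steps (9 to 29: steps 5–7 and 9–19).

**Three steps most likely to fail**

Step 18 (key ring closure). Enolisation of the hindered, di-ortho-substituted ketone may be slow. Reversible addition of pyrrolidine at C9 could then compete; the enamine so formed can expel the ring oxygen of flavan 1 as phenoxide, and re-closure would scramble C2 of flavan 1. The fallback avoids the amine and sets out from 26. TMSOTf and i-Pr2NEt in CH2Cl2 at −78 °C should convert the ketone into the trimethylsilyl enol ether of 26 F1. A catalytic amount of TMSOTf at −78 °C should then trigger an intramolecular Mukaiyama aldol addition onto the aldehyde to give the cyclised β-silyloxy ketone F2. DBU in CH2Cl2 should eliminate trimethylsilanol (E1cB) and return the route to 28.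

Step 15 (double Mitsunobu closure). The alkoxyphosphonium intermediates may ionise before ring closure: the benzylic one is para to the C4 benzyloxy group and the other is allylic. That would erode the inversion (2,3-trans chromans) or lead to elimination. The fallback sets out from bis-ketone 22, in which each ketone is in equilibrium with its six-membered cyclic hemiketal. Et3SiH with BF3·OEt2 in CH2Cl2/MeCN at −78 to −40 °C should ionise the hemiketals to cyclic oxocarbenium ions. Hydride is expected to add axially, anti to the 3-benzyloxy group, which should sit pseudoaxial to avoid allylic strain with the C2 substituent; this would give the 2,3-cis chromans directly. This reductive etherification replaces steps 14 and 15, makes no new isolable compound (F0) and returns to the route at 24.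

Step 13 (double exchange and double acylation). One site may fail to exchange, or the hindered aryllithium may take the α-proton of the amide, leaving mono-acylated or protonated material. The fallback installs one flavan at a time, from 20. n-BuLi (1.05 equiv, THF, −78 °C) should exchange only the aryl bromide, the vinyl bromide being slower. The lithium phenoxide of 8 then gives the mono-ketone F3. Zn(BH4)2 gives the anti alcohol F4, and PPh3/DIAD closes the first pyran ring to the mono-chroman vinyl bromide F5. t-BuLi (2.1 equiv) and the lithium phenoxide of 8 give the enone F6, and Zn(BH4)2 gives the allylic alcohol F7. A second Mitsunobu closure returns the route to 24.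

**Further compounds**

F1 | step 18 | trimethylsilyl enol ether of 26 | O=C/C([C@H]3Oc4cc(OCc5ccccc5)cc(OCc5ccccc5)c4C[C@H]3OCc5ccccc5)=C\c1c([C@H]3Oc4cc(OCc5ccccc5)cc(OCc5ccccc5)c4C[C@H]3OCc5ccccc5)cc(OCc5ccccc5)c(OCc5ccccc5)c1C(O[Si](C)(C)C)=COCc5ccccc5
F2 | step 18 | cyclised β-silyloxy ketone, 6-(benzyloxy)-7-(trimethylsilyloxy)-6,7-dihydrobenzo[7]annulen-5-one carrying both flavan units | O=C1C(OCc5ccccc5)C(O[Si](C)(C)C)C([C@H]3Oc4cc(OCc5ccccc5)cc(OCc5ccccc5)c4C[C@H]3OCc5ccccc5)=Cc2c([C@H]3Oc4cc(OCc5ccccc5)cc(OCc5ccccc5)c4C[C@H]3OCc5ccccc5)cc(OCc5ccccc5)c(OCc5ccccc5)c21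
F0 | step 15 | none | none
F3 | step 13 | mono-ketone (aryl ketone at C1, vinyl bromide intact) | CC(C)(C)[Si](C)(C)OC/C(Br)=C\c1c(C(=O)[C@H](OCc5ccccc5)Cc2c(O)cc(OCc5ccccc5)cc2OCc5ccccc5)cc(OCc5ccccc5)c(OCc5ccccc5)c1C(O[Si](C)(C)C(C)(C)C)COCc5ccccc5
F4 | step 13 | anti alcohol from F3 | CC(C)(C)[Si](C)(C)OC/C(Br)=C\c1c([C@H](O)[C@H](OCc5ccccc5)Cc2c(O)cc(OCc5ccccc5)cc2OCc5ccccc5)cc(OCc5ccccc5)c(OCc5ccccc5)c1C(O[Si](C)(C)C(C)(C)C)COCc5ccccc5
F5 | step 13 | mono-chroman vinyl bromide (flavan 2 in place) | CC(C)(C)[Si](C)(C)OC/C(Br)=C\c1c([C@H]3Oc4cc(OCc5ccccc5)cc(OCc5ccccc5)c4C[C@H]3OCc5ccccc5)cc(OCc5ccccc5)c(OCc5ccccc5)c1C(O[Si](C)(C)C(C)(C)C)COCc5ccccc5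
F6 | step 13 | enone (C8 acylated, flavan 2 in place) | CC(C)(C)[Si](C)(C)OC/C(C(=O)[C@H](OCc5ccccc5)Cc2c(O)cc(OCc5ccccc5)cc2OCc5ccccc5)=C\c1c([C@H]3Oc4cc(OCc5ccccc5)cc(OCc5ccccc5)c4C[C@H]3OCc5ccccc5)cc(OCc5ccccc5)c(OCc5ccccc5)c1C(O[Si](C)(C)C(C)(C)C)COCc5ccccc5
F7 | step 13 | allylic alcohol from F6 | CC(C)(C)[Si](C)(C)OC/C([C@H](O)[C@H](OCc5ccccc5)Cc2c(O)cc(OCc5ccccc5)cc2OCc5ccccc5)=C\c1c([C@H]3Oc4cc(OCc5ccccc5)cc(OCc5ccccc5)c4C[C@H]3OCc5ccccc5)cc(OCc5ccccc5)c(OCc5ccccc5)c1C(O[Si](C)(C)C(C)(C)C)COCc5ccccc5
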